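Elemane numbering is used throughout: ring C5–C10; C10 carries CH3 (C14) and the vinyl group C1=C2; C5 carries C4(=C3)–C15; C7 carries C11(=C13)–C12. β is the ring face of the C14 methyl, α the opposite face. TBS = tert-butyldimethylsilyl, TES = triethylsilyl, PMB = 4-methoxybenzyl, Tf = trifluoromethanesulfonyl.

## Structural features

The target has a single carbocycle, the cyclohexane C5–C10, in which five of six ring atoms are stereocentres and only C9 is a methylene. C10 is quaternary (β-methyl, α-vinyl) and adjoins C5, whose 3-hydroxyprop-1-en-2-yl group (C4=C3, C15–OH) is α, so the vinyl and 2-propenyl groups are cis and vicinal. C6 (OH), C7 (acrylic acid unit C11=C13/C12) and C8 (acyloxy) follow contiguously with all three substituents β. In the chair that keeps the C5, C6 and C8 substituents equatorial the C7 substituent is axial, so C7 is the contra-thermodynamic centre and must not sit α to a carbonyl once set. The ester is (R)-3,4-dihydroxy-2-methylidenebutanoate, a sixth stereocentre outside the ring.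

Fragile points:
- two acrylate-type acceptors and three further terminal alkenes, which rule out hydrogenation and late electrophilic oxidants;
- the C12 acid, cis to 6-OH and poised for γ-lactonisation under acid;
- the side-chain 4'-OH, which can attack its own ester carbonyl under base;
- possible O8→O6 acyl shift;
- the 1,5-diene C2=C1–C10–C5–C4=C3, which can undergo Cope rearrangement on strong heating.

The real difficulties are the quaternary C10 next to C5 with cis alkenyl groups, the all-cis C6–C7–C8 triad, and unveiling the hydroxy acid last. The key step exploits the fact that the vinyl group (C1=C2 on C10) and the 2-propenyl group (C4=C3 on C5) are the two halves of a cyclobutene C10–C1=C4–C5 cut by ethylene. A four-membered ring can only be cis-fused to ring C5–C10, so the cis relation is guaranteed.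

## Logic of the disconnections

39 to 38: four O–Si bonds are cut last. All hydroxyls are unmasked in one mildly acidic fluoride step, so the lactonisation-prone hydroxy acid exists only at the end. The forward step must be non-basic and cold.

38 to 36 to 35: the C12 carboxyl is traced to a PMB-protected primary allylic alcohol. Carrying C12 as an ether removes a second Michael acceptor and a lactonisable ester from all earlier steps. The demand is selective PMB removal and a two-stage oxidation that spares C15–OTBS.

35 to 26 + 33: the C8–O acyl bond is cut, which splits off the whole side chain as the acid 33. The forward esterification must acylate a secondary alcohol flanked by an axial C7 substituent, with 6-OH blocked.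

26 to 25 to 24 to 23: the C7–H bond and the C8–O bond are traced to an alkenyl oxirane made by hydroxyl-directed epoxidation. This relays the whole triad from C6: epoxide syn to 6β-OH, then hydride to C7 with inversion. The demands are delivery of hydride to the ring terminus of the allyl system and survival of a tertiary allylic epoxide.

23 to 17 + 22, and 17 to 16 to 15 to 13: the C7–C11 bond is cut as an alkenyl iodide/alkenylstannane pair, the C6 carbinol is traced to a ketone, and the C7=C8 unsaturation to ketone 13. This reduces the problem to a single ketone. The forward reduction of 16 must be reagent-controlled because the ring of 16 has no strong conformational bias.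

13 to 12 to 11: the C6 oxidation level is adjusted (O–Si bond, then C–H). This reaches the ring-opening product with its silyl ether, at the cost of a selective TES removal next to a primary TBS ether.

11 to 9 + 10 (key): the C1=C2 and C4=C3 double bonds are cut, joining C1 to C4 in a cyclobutene and releasing ethylene. Two alkenyl groups and their cis relation collapse into one strained ring. The forward step needs only chemoselective opening of a trisubstituted cyclobutene.

9 to 8 to 7 to 6 to 5 to 4 to 3: the C4–C15 bond is cut (hydroxymethylation of an enol triflate), the triflate is traced to a cyclobutanone and that to an exocyclic methylene. The C6 carbonyl is masked as a silyl ether so that no 1,3-dicarbonyl is ever present. Enolisation of 6 must go toward C1.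

3 to 1 + 2: the C10–C1 and C5–C4 bonds are cut in a [2+2] sense. Head-to-head addition of 2 puts the functionalised cyclobutane carbon on C5, as the target requires, and fixes both ring-fusion centres in one step from two commodity chemicals. The forward step must be enantioselective.

33 to 32 to 31 to 30 to 29 to 28 to 27: the C1'–C2' bond is cut (carbonylation of an enol triflate) and the 2-methylidene carbon is traced to a methyl ketone made from a glycerate ester. The stereocentre comes from the chiral pool and must not be enolised.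

22 to 21 to 20 to 18 + 19: the C–Sn and C–O bonds are cut, which gives two commercial materials.

## Other disconnections considered

Alternative 1: The ring is cut at C9–C10 and C5–C6. Forward, the tethered triene A1 (a 4-(silyloxymethyl)butenolide joined through a diisopropylsilylene to the C8 oxygen of a 1,3-bis(silyloxy)diene) would be heated. The diene C9=C8–C7=C6 would add across the butenolide alkene C5=C10 in a type 2 intramolecular Diels–Alder reaction to give the bridged silaketal A2.
- In its favour: one step would build the ring, the quaternary C10, C5 and C6. The oxygen atoms on C6 and C8 and the C11–C12 arm on C7 would already be present, and the butenolide geometry fixes the cis relation of C1 and C4.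
- Against it here: C14 arrives oxygenated and must be reduced to a methyl group at a neopentyl position. The lactone must be dismantled into a vinyl group (adding C2) and a 2-propenyl alcohol (adding C3 and C15). C13 is missing. Hydrolysis of the bridgehead enol ether would set C7 by protonation, which favours the equatorial, wrong epimer. A1 is achiral, so the absolute configuration would have to come from an enantioselective thermal cycloaddition through a strained bridged transition state.
- Comparison: on structure A2 is the better intermediate, because it carries the C6 and C8 oxygens and the C7 carbon arm that the chosen plan adds in eight steps after 11. On mechanism the two are equal in one respect: both fix the C10/C5 cis pair by a ring constraint. On step economy the chosen plan should be shorter, since 11 already has C14 as a methyl group and C1–C4 and C15 at their final oxidation levels.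

Alternative 2: The ring is cut at C6–C7. Forward, CrCl2 (divalent chromium) would convert the allylic bromide of the open-chain aldehyde A3 into an allylchromium species whose γ-carbon C7 adds to the C6 aldehyde, giving the hydroxy ester A4.
- In its favour: the hydroxy α-methylene ester motif would be created exactly as it stands in the target, C6 and C7 being set together through a closed transition state, with no later change of oxidation level at C12.
- Against it here: A3 must hold the quaternary C10 and the C5 and C8 stereocentres in an open chain with no ring to relay them. Its aldehyde is α-branched and β,γ-unsaturated, hence prone to epimerisation and conjugation. The ring closure would have to deliver the all-cis triad with C7 axial, which depends on how the chain folds. The free γ-hydroxy ester A4 can lactonise.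
- Comparison: on structure the two plans are equal, meeting at nearly the same late intermediate (A4 corresponds to 26 with a different protecting-group pattern). On mechanism the alternative sets two centres in one organometallic step where the chosen plan uses a three-step relay. On step economy the alternative is the better from A4 onward (about four steps to the target, against the steps from 26), but its front end, the acyclic construction of A3, would be much longer than the seven steps to 9.

Alternative 3: The bond C9–C10 is cut and an O–C2 bond is added, which expands the carbocycle to an eight-membered enol ether. Forward, heating the 2-methylene-oxocene A5 would bring about a Claisen rearrangement that contracts the ring to the cyclohexanone A6.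
- In its favour: the sigmatropic step would make the quaternary C10 stereospecifically from the ring alkene geometry. It delivers the vinyl group and a C8 carbonyl at once, and C5, C6 and C7 arrive fully substituted.
- Against it here: A5 is a medium-ring lactone-derived enol ether with three contiguous stereocentres and a Z-trisubstituted alkene, so its synthesis would be long. The rearrangement temperature endangers the 1,5-diene of A6 (Cope) and the α-stereocentre C7, which is axial and next to the new ketone. The C8 ketone must then be reduced to the β-alcohol beside that axial group.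
- Comparison: on structure the alternative is the better in that its key step supplies the C8 oxygen and has the C7 arm in place. On mechanism the two are equal in releasing the C10 vinyl group by a reagent-light, thermodynamically driven step. The chosen plan is the safer in that the C10/C5 relation follows from a cis ring fusion and not from a transition-state preference. On step economy the chosen plan should win because 9 is seven steps from commodity materials.

Key step: step 8

**Remarks and assumptions**

- A 1,1-dialkoxyethene would add to 1 head-to-tail. Its acetal carbon would be bonded to C10, and the derived cyclobutanone, enol triflate and hydroxymethyl group would end on C1. Ethenolysis would then give the constitutional isomer with the hydroxymethyl-vinyl group on C10. Allene (2) adds head-to-head and is used instead, and the structures of 9 and 11 are then regiochemically consistent with the target.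
- The configuration at C6 in 4–12 is immaterial, since C6 becomes a ketone in 13. The alcohol expected from convex-face attack is drawn.
- The target is assumed to be isolable as the free γ-hydroxy acid if it is kept cold and is not exposed to strong acid or base.

## Route

Step 1
Reactants: 1 3-methylcyclohex-2-en-1-one; 2 propa-1,2-diene (allene)
Product: 3 (1R,6S)-6-methyl-8-methylidenebicyclo[4.2.0]octan-2-one
Conditions: AlBr3-activated chiral B-aryl oxazaborolidine (prolinol-derived; the ligand antipode that gives the 1R,6S series), allene (excess), CH2Cl2, hν (366 nm), −75 °C; then basic Al2O3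
Reagents that add atoms: none
Why: Proposed new method: the AlBr3-activated oxazaborolidine binds the enone carbonyl, shifts its absorption so that only the complexed enone is excited at 366 nm and shields one face of C5=C10, while allene should add head-to-head as in the uncatalysed enone–allene [2+2] photocycloaddition (central allene carbon to the α-carbon C5, terminal carbon to C10), which places the methylidene-bearing carbon C4 on C5; the closest known reaction type is the same chiral-Lewis-acid-catalysed intermolecular [2+2] photocycloaddition of cyclohex-2-enones with simple alkenes, here extended to a cumulene; C5 and C10 are set together and any trans-fused adduct epimerises at C5 (α to the ketone) to the cis-fused ketone on alumina.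

Step 2
Reactants: 3 (1R,6S)-6-methyl-8-methylidenebicyclo[4.2.0]octan-2-one
Product: 4 (1R,2S,6S)-6-methyl-8-methylidenebicyclo[4.2.0]octan-2-ol
Conditions: NaBH4, MeOH, 0 °C
Reagents that add atoms: none
Why: Borohydride reduction of the ketone from the convex face (anti to the cyclobutane) should give the endo alcohol; the alkene is inert and the C6 configuration is erased again in step 10.

Step 3
Reactants: 4 (1R,2S,6S)-6-methyl-8-methylidenebicyclo[4.2.0]octan-2-ol
Product: 5 triethyl{[(1R,2S,6S)-6-methyl-8-methylidenebicyclo[4.2.0]octan-2-yl]oxy}silane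
Conditions: Et3SiCl, imidazole, DMAP (cat.), DMF, 25 °C
Reagents that add atoms: chlorotriethylsilane, CC[Si](Cl)(CC)CC
Why: Standard silylation of a secondary alcohol; masking C6 as an ether prevents a 1,3-dicarbonyl (and its retro-Claisen opening) from forming in step 4.

Step 4
Reactants: 5 triethyl{[(1R,2S,6S)-6-methyl-8-methylidenebicyclo[4.2.0]octan-2-yl]oxy}silane
Product: 6 (1S,5S,6R)-1-methyl-5-(triethylsilyloxy)bicyclo[4.2.0]octan-7-one
Conditions: O3, pyridine, CH2Cl2, −78 °C
Reagents that add atoms: ozone, [O-][O+]=O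
Why: Ozonolysis of the only alkene, a 1,1-disubstituted one; with pyridine the carbonyl oxide should collapse directly to the cyclobutanone and formaldehyde without a peroxidic work-up, and the silyl ether is inert.

Step 5
Reactants: 6 (1S,5S,6R)-1-methyl-5-(triethylsilyloxy)bicyclo[4.2.0]octan-7-one
Product: 7 (1S,5S,6R)-1-methyl-5-(triethylsilyloxy)bicyclo[4.2.0]oct-7-en-7-yl trifluoromethanesulfonate
Conditions: KN(SiMe3)2, PhNTf2 (present from the start), THF, −78 °C
Reagents that add atoms: N-phenylbis(trifluoromethanesulfonimide), O=S(=O)(N(c1ccccc1)S(=O)(=O)C(F)(F)F)C(F)(F)F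
Why: Kinetic enolisation with in situ triflation; the bulky amide should remove a proton from the C1 methylene rather than the hindered ring-fusion C5–H, whose enolate would place a double bond at the ring fusion and expel the C6 silyloxy group.

Step 6
Reactants: 7 (1S,5S,6R)-1-methyl-5-(triethylsilyloxy)bicyclo[4.2.0]oct-7-en-7-yl trifluoromethanesulfonate
Product: 8 [(1S,5S,6S)-1-methyl-5-(triethylsilyloxy)bicyclo[4.2.0]oct-7-en-7-yl]methanol
Conditions: Bu3SnCH2OH, Pd(PPh3)4 (cat.), LiCl, 1,4-dioxane, 90 °C
Reagents that add atoms: (tributylstannyl)methanol, CCCC[Sn](CCCC)(CCCC)CO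
Why: Stille hydroxymethylation of an alkenyl triflate; oxidative addition at the cyclobutenyl C–O bond, transfer of the hydroxymethyl group from tin and reductive elimination install C15 on C4 without touching a stereocentre.

Step 7
Reactants: 8 [(1S,5S,6S)-1-methyl-5-(triethylsilyloxy)bicyclo[4.2.0]oct-7-en-7-yl]methanol
Product: 9 tert-butyl(dimethyl){[(1S,5S,6S)-1-methyl-5-(triethylsilyloxy)bicyclo[4.2.0]oct-7-en-7-yl]methoxy}silane
Conditions: t-BuMe2SiCl, imidazole, CH2Cl2, 25 °C
Reagents that add atoms: tert-butylchlorodimethylsilane, CC(C)(C)[Si](C)(C)Cl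
Why: Routine silylation of a primary allylic alcohol, giving two silyl ethers of different lability for step 9.

Step 8
Reactants: 9 tert-butyl(dimethyl){[(1S,5S,6S)-1-methyl-5-(triethylsilyloxy)bicyclo[4.2.0]oct-7-en-7-yl]methoxy}silane; 10 ethene
Product: 11 tert-butyl({2-[(1S,2S,6S)-2-ethenyl-2-methyl-6-[(triethylsilyl)oxy]cyclohexyl]prop-2-en-1-yl}oxy)dimethylsilane (10β-methyl; 10α-vinyl; 5α-propenyl; 6α-OTES)
Conditions: second-generation Grubbs catalyst RuCl2(=CHPh)(H2IMes)(PCy3) (5 mol%), ethene (1 atm), CH2Cl2, 25–40 °C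
Reagents that add atoms: none
Why: The catalyst is converted by ethene into a ruthenium methylidene, which undergoes [2+2] cycloaddition with the strained cyclobutene C1=C4 with the metal on the less substituted carbon C1; cycloreversion of the metallacyclobutane opens the four-membered ring, creating C4=C3 and a ruthenium alkylidene on C1, and a second ethene converts this into C1=C2 and returns the methylidene. The closest known reaction type is the ring-opening cross-metathesis (ethenolysis) of cyclobutenes obtained from enone [2+2] photoadducts. No ring is closed and no stereocentre is formed; the cis relation of the C10 vinyl and C5 propenyl groups is inherited from the cis ring fusion of 9 and the quaternary centre is untouched. The step needs chemoselective opening without oligomerisation or secondary metathesis: release of about 30 kcal/mol of ring strain makes the opening irreversible, excess ethene caps the alkylidene, and the two product alkenes (one 1,1-disubstituted, one vinyl group on a quaternary carbon) are poor metathesis partners whose only ring closure would rebuild the cyclobutene. Both silyl ethers are inert to the catalyst.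

Step 9
Reactants: 11 tert-butyl({2-[(1S,2S,6S)-2-ethenyl-2-methyl-6-[(triethylsilyl)oxy]cyclohexyl]prop-2-en-1-yl}oxy)dimethylsilane
Product: 12 10β-methyl-10α-vinyl-5α-[3-(TBS-oxy)prop-1-en-2-yl]cyclohexan-6α-ol
Conditions: pyridinium p-toluenesulfonate (cat.), MeOH/CH2Cl2, 0 °C
Reagents that add atoms: none
Why: Acid-catalysed methanolysis cleaves the triethylsilyl ether much faster than the primary tert-butyldimethylsilyl ether, so C6–OH alone should be freed.

Step 10
Reactants: 12 10β-methyl-10α-vinyl-5α-[3-(TBS-oxy)prop-1-en-2-yl]cyclohexan-6α-ol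
Product: 13 10β-methyl-10α-vinyl-5α-[3-(TBS-oxy)prop-1-en-2-yl]cyclohexan-6-one
Conditions: Dess–Martin periodinane, pyridine, CH2Cl2, 0 → 25 °C
Reagents that add atoms: none
Why: Dess–Martin oxidation is buffered and non-enolising, so the β,γ-unsaturated ketone should form without epimerisation at C5 or migration of C4=C3 into conjugation.

Step 11
Reactants: 13 10β-methyl-10α-vinyl-5α-[3-(TBS-oxy)prop-1-en-2-yl]cyclohexan-6-one
Product: 15 10β-methyl-10α-vinyl-5α-[3-(TBS-oxy)prop-1-en-2-yl]cyclohex-7-en-6-one, via trimethylsilyl enol ether 14 (not isolated)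
Conditions: LiN(iPr)2, Me3SiCl (in situ), THF, −78 °C; then Pd(OAc)2, MeCN, 25 °C
Reagents that add atoms: none
Why: Saegusa–Ito dehydrogenation; the amide base removes the accessible C7 proton rather than the hindered C5 methine, the silyl enol ether is palladated and β-hydride elimination gives the C7=C8 enone, the only enone possible because C10 is quaternary.

Step 12
Reactants: 15 10β-methyl-10α-vinyl-5α-[3-(TBS-oxy)prop-1-en-2-yl]cyclohex-7-en-6-one
Product: 16 7-iodo-10β-methyl-10α-vinyl-5α-[3-(TBS-oxy)prop-1-en-2-yl]cyclohex-7-en-6-one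
Conditions: I2, pyridine, CH2Cl2, 25 °C
Reagents that add atoms: iodine, II
Why: α-Iodination of an enone by conjugate addition of pyridine, iodination of the enolate and elimination (Baylis–Hillman-type manifold); the isolated alkenes have no comparable pathway.

Step 13
Reactants: 16 7-iodo-10β-methyl-10α-vinyl-5α-[3-(TBS-oxy)prop-1-en-2-yl]cyclohex-7-en-6-one
Product: 17 (6S)-7-iodo-10β-methyl-10α-vinyl-5α-[3-(TBS-oxy)prop-1-en-2-yl]cyclohex-7-en-6β-ol
Conditions: (R)-2-methyl-CBS-oxazaborolidine, catecholborane, toluene, −78 → −40 °C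
Reagents that add atoms: none
Why: Corey–Bakshi–Shibata reduction; the in-plane α-iodoalkenyl arm acts as the large group, so the (R)-catalyst should deliver hydride to the α face of C6=O and set the 6β-alcohol by reagent control, while catecholborane at low temperature does not hydroborate the terminal alkenes.

Step 14
Reactants: 18 2,3-dibromoprop-1-ene; 19 (4-methoxyphenyl)methanol
Product: 20 1-{[(2-bromoprop-2-en-1-yl)oxy]methyl}-4-methoxybenzene
Conditions: NaH, THF, 0 → 25 °C
Reagents that add atoms: none
Why: Williamson etherification; the alkoxide displaces the allylic bromide and the vinylic bromide is inert.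

Step 15
Reactants: 20 1-{[(2-bromoprop-2-en-1-yl)oxy]methyl}-4-methoxybenzene
Product: 22 tributyl{3-[(4-methoxybenzyl)oxy]prop-1-en-2-yl}stannane, via alkenyllithium 21 (not isolated)
Conditions: t-BuLi (2 equiv), Et2O, −78 °C; then Bu3SnCl, −78 → 25 °C
Reagents that add atoms: tributyltin chloride, CCCC[Sn](Cl)(CCCC)CCCC
Why: Bromine–lithium exchange on the vinylic bromide gives a 2-lithioallyl ether that is stable at −78 °C and is stannylated at carbon.

Step 16
Reactants: 17 (6S)-7-iodo-10β-methyl-10α-vinyl-5α-[3-(TBS-oxy)prop-1-en-2-yl]cyclohex-7-en-6β-ol; 22 tributyl{3-[(4-methoxybenzyl)oxy]prop-1-en-2-yl}stannane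
Product: 23 7-[3-(PMB-oxy)prop-1-en-2-yl]-10β-methyl-10α-vinyl-5α-[3-(TBS-oxy)prop-1-en-2-yl]cyclohex-7-en-6β-ol
Conditions: Pd2(dba)3 (cat.), AsPh3, CuI (cat.), N-methylpyrrolidone, 45 °C
Reagents that add atoms: none
Why: Stille coupling of an alkenyl iodide with a 1-substituted alkenylstannane under arsine and copper co-catalysis forms C7–C11; the free alcohol is tolerated and C12 enters as an ether, so no second Michael acceptor is created.

Step 17
Reactants: 23 7-[3-(PMB-oxy)prop-1-en-2-yl]-10β-methyl-10α-vinyl-5α-[3-(TBS-oxy)prop-1-en-2-yl]cyclohex-7-en-6β-ol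
Product: 24 7β,8β-epoxy-7α-[3-(PMB-oxy)prop-1-en-2-yl]-10β-methyl-10α-vinyl-5α-[3-(TBS-oxy)prop-1-en-2-yl]cyclohexan-6β-ol
Conditions: VO(acac)2 (cat.), t-BuOOH, CH2Cl2, 0 °C
Reagents that add atoms: tert-butyl hydroperoxide, CC(C)(C)OO
Why: Hydroxyl-directed epoxidation: the vanadium alkoxide of 6β-OH delivers oxygen to the allylic C7=C8 alkene on the β face, far faster than to the two homoallylic or the remote alkenes; the acid-sensitive tertiary allylic epoxide is silylated without delay.

Step 18
Reactants: 24 7β,8β-epoxy-7α-[3-(PMB-oxy)prop-1-en-2-yl]-10β-methyl-10α-vinyl-5α-[3-(TBS-oxy)prop-1-en-2-yl]cyclohexan-6β-ol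
Product: 25 7β,8β-epoxy-7α-[3-(PMB-oxy)prop-1-en-2-yl]-10β-methyl-6β-(TES-oxy)-10α-vinyl-5α-[3-(TBS-oxy)prop-1-en-2-yl]cyclohexane
Conditions: Et3SiCl, imidazole, DMAP (cat.), DMF, 25 °C
Reagents that add atoms: chlorotriethylsilane, CC[Si](Cl)(CC)CC
Why: Basic silylation of the epoxy alcohol; it leaves the epoxide intact and makes C8–OH the only free hydroxyl after step 19.

Step 19
Reactants: 25 7β,8β-epoxy-7α-[3-(PMB-oxy)prop-1-en-2-yl]-10β-methyl-6β-(TES-oxy)-10α-vinyl-5α-[3-(TBS-oxy)prop-1-en-2-yl]cyclohexane
Product: 26 7β-[3-(PMB-oxy)prop-1-en-2-yl]-10β-methyl-6β-(TES-oxy)-10α-vinyl-5α-[3-(TBS-oxy)prop-1-en-2-yl]cyclohexan-8β-ol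
Conditions: Pd2(dba)3·CHCl3 (cat.), n-Bu3P, HCO2H, Et3N, 1,4-dioxane, 25 °C
Reagents that add atoms: none
Why: Palladium-catalysed formate hydrogenolysis of an alkenyl oxirane: zerovalent palladium ionises the allylic C7–O bond with inversion (metal on the α face, also the face remote from both β-oxygens), formate decarboxylates to a palladium hydride, and hydride is delivered to the more substituted allyl terminus C7 from the α face, which keeps C11=C13 terminal and leaves 8β-OH with H7α, i.e. the all-cis triad.

Step 20
Reactants: 27 methyl (2S)-2,3-dihydroxypropanoate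
Product: 28 methyl (2S)-2,3-bis(TBS-oxy)propanoate
Conditions: t-BuMe2SiCl, imidazole, DMF, 25 °C
Reagents that add atoms: tert-butylchlorodimethylsilane, CC(C)(C)[Si](C)(C)Cl
Why: Exhaustive silylation of the chiral-pool diol; silyl ethers are chosen so that the final deprotection needs fluoride only.

Step 21
Reactants: 28 methyl (2S)-2,3-bis(TBS-oxy)propanoate
Product: 29 (2S)-2,3-bis(TBS-oxy)-N-methoxy-N-methylpropanamide
Conditions: MeNH(OMe)·HCl, i-PrMgCl, THF, −20 → 0 °C
Reagents that add atoms: N,O-dimethylhydroxylamine hydrochloride, CNOC.Cl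
Why: Direct aminolysis of the ester by the magnesium amide gives the Weinreb amide at low temperature without enolising the α-silyloxy centre.

Step 22
Reactants: 29 (2S)-2,3-bis(TBS-oxy)-N-methoxy-N-methylpropanamide
Product: 30 (3S)-3,4-bis(TBS-oxy)butan-2-one
Conditions: MeMgBr, THF, 0 °C
Reagents that add atoms: methylmagnesium bromide, C[Mg]Br
Why: Weinreb ketone synthesis; the chelated tetrahedral intermediate prevents over-addition and releases the methyl ketone on work-up.

Step 23
Reactants: 30 (3S)-3,4-bis(TBS-oxy)butan-2-one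
Product: 31 (3S)-3,4-bis(TBS-oxy)but-1-en-2-yl trifluoromethanesulfonate
Conditions: KN(SiMe3)2, PhNTf2 (present from the start), THF, −78 °C
Reagents that add atoms: N-phenylbis(trifluoromethanesulfonimide), O=S(=O)(N(c1ccccc1)S(=O)(=O)C(F)(F)F)C(F)(F)F
Why: Kinetic deprotonation occurs at the methyl group rather than at the hindered α-silyloxy methine, so the stereocentre is not enolised and the terminal enol triflate results.

Step 24
Reactants: 31 (3S)-3,4-bis(TBS-oxy)but-1-en-2-yl trifluoromethanesulfonate
Product: 33 (3R)-3,4-bis(TBS-oxy)-2-methylidenebutanoic acid, via mixed acetic anhydride 32 (not isolated)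
Conditions: Pd(OAc)2 (cat.), PPh3, CO (1 atm), KOAc, DMF, 25–60 °C; then H2O (pH 4–5)
Reagents that add atoms: carbon monoxide, [C-]#[O+]; potassium acetate, CC(=O)[O-].[K+]; water, O
Why: Palladium-catalysed hydroxycarbonylation of an alkenyl triflate: oxidative addition, CO insertion and capture of the acylpalladium by acetate give a mixed anhydride that hydrolyses on work-up to the 2-substituted acrylic acid; the descriptor changes from S to R only through the change in substituent priorities.

Step 25
Reactants: 26 7β-[3-(PMB-oxy)prop-1-en-2-yl]-10β-methyl-6β-(TES-oxy)-10α-vinyl-5α-[3-(TBS-oxy)prop-1-en-2-yl]cyclohexan-8β-ol; 33 (3R)-3,4-bis(TBS-oxy)-2-methylidenebutanoic acid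
Product: 35 8β-O-[(3R)-3,4-bis(TBS-oxy)-2-methylidenebutanoyl] ester of 26, via trichlorobenzoyl mixed anhydride 34 (not isolated)
Conditions: 2,4,6-trichlorobenzoyl chloride, Et3N, THF, 25 °C; then 26, DMAP, toluene, 25 °C
Reagents that add atoms: none
Why: Yamaguchi esterification; DMAP attacks the less hindered acryloyl carbonyl of the mixed anhydride and the resulting acylpyridinium acylates the equatorial C8–OH, the only free hydroxyl, without touching a stereocentre.

Step 26
Reactants: 35 8β-O-[(3R)-3,4-bis(TBS-oxy)-2-methylidenebutanoyl] ester of 26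
Product: 36 8β-[(3R)-3,4-bis(TBS-oxy)-2-methylidenebutanoyloxy]-7β-(3-hydroxyprop-1-en-2-yl)-10β-methyl-6β-(TES-oxy)-10α-vinyl-5α-[3-(TBS-oxy)prop-1-en-2-yl]cyclohexane
Conditions: 2,3-dichloro-5,6-dicyano-1,4-benzoquinone, CH2Cl2/pH 7 buffer, 0 °C
Reagents that add atoms: none
Why: Oxidative cleavage of the 4-methoxybenzyl ether by hydride abstraction and hydrolysis of the oxocarbenium ion; silyl ethers, the ester and the unactivated alkenes are inert, and any over-oxidation would only lead to the aldehyde wanted next.

Step 27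
Reactants: 36 8β-[(3R)-3,4-bis(TBS-oxy)-2-methylidenebutanoyloxy]-7β-(3-hydroxyprop-1-en-2-yl)-10β-methyl-6β-(TES-oxy)-10α-vinyl-5α-[3-(TBS-oxy)prop-1-en-2-yl]cyclohexane
Product: 38 2-{8β-[(3R)-3,4-bis(TBS-oxy)-2-methylidenebutanoyloxy]-10β-methyl-6β-(TES-oxy)-10α-vinyl-5α-[3-(TBS-oxy)prop-1-en-2-yl]cyclohexan-7β-yl}prop-2-enoic acid, via enal 37 (not isolated)
Conditions: Dess–Martin periodinane, pyridine, CH2Cl2, 0 °C; then NaClO2, NaH2PO4, 2-methylbut-2-ene, t-BuOH/H2O, 0 °C
Reagents that add atoms: sodium chlorite, [Na+].[O-]Cl=O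
Why: Dess–Martin oxidation of the only free (primary allylic) alcohol followed by Pinnick oxidation of the enal; chlorite oxidises only the aldehyde, the alkene scavenger removes hypochlorite, and neither stage is basic enough to move C11=C13 into conjugation or epimerise C7.

Step 28
Reactants: 38 2-{8β-[(3R)-3,4-bis(TBS-oxy)-2-methylidenebutanoyloxy]-10β-methyl-6β-(TES-oxy)-10α-vinyl-5α-[3-(TBS-oxy)prop-1-en-2-yl]cyclohexan-7β-yl}prop-2-enoic acid
Product: 39 2-[(1S,2S,3S,4S,6R)-6-{[(3R)-3,4-dihydroxy-2-methylidenebutanoyl]oxy}-4-ethenyl-2-hydroxy-3-(3-hydroxyprop-1-en-2-yl)-4-methylcyclohexyl]prop-2-enoic acid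
Conditions: HF·pyridine, pyridine, THF, 0 → 25 °C; cold neutral work-up
Reagents that add atoms: none
Why: Fluoride-driven cleavage of all four silyl ethers under buffered, weakly acidic conditions, which avoid the base-induced attack of the side-chain 4'-OH on its own ester and keep acid-catalysed lactonisation of the C12 acid onto 6-OH to a minimum.

## Compound list

1 | 3-methylcyclohex-2-en-1-one | CC1=CC(=O)CCC1 | starting material
2 | propa-1,2-diene (allene) | C=C=C | starting material
3 | (1R,6S)-6-methyl-8-methylidenebicyclo[4.2.0]octan-2-one | C3[C@]1(C)CCCC(=O)[C@@H]1C3=C | intermediate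
4 | (1R,2S,6S)-6-methyl-8-methylidenebicyclo[4.2.0]octan-2-ol | C3[C@]1(C)CCC[C@H](O)[C@@H]1C3=C | intermediate
5 | triethyl{[(1R,2S,6S)-6-methyl-8-methylidenebicyclo[4.2.0]octan-2-yl]oxy}silane | C3[C@]1(C)CCC[C@H](O[Si](CC)(CC)CC)[C@@H]1C3=C | intermediate
6 | (1S,5S,6R)-1-methyl-5-(triethylsilyloxy)bicyclo[4.2.0]octan-7-one | C3[C@]1(C)CCC[C@H](O[Si](CC)(CC)CC)[C@@H]1C3=O | intermediate
7 | (1S,5S,6R)-1-methyl-5-(triethylsilyloxy)bicyclo[4.2.0]oct-7-en-7-yl trifluoromethanesulfonate | C3[C@]1(C)CCC[C@H](O[Si](CC)(CC)CC)[C@@H]1C=3OS(=O)(=O)C(F)(F)F | intermediate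
8 | [(1S,5S,6S)-1-methyl-5-(triethylsilyloxy)bicyclo[4.2.0]oct-7-en-7-yl]methanol | C3[C@]1(C)CCC[C@H](O[Si](CC)(CC)CC)[C@@H]1C=3CO | intermediate
9 | tert-butyl(dimethyl){[(1S,5S,6S)-1-methyl-5-(triethylsilyloxy)bicyclo[4.2.0]oct-7-en-7-yl]methoxy}silane | C3[C@]1(C)CCC[C@H](O[Si](CC)(CC)CC)[C@@H]1C=3CO[Si](C)(C)C(C)(C)C | intermediate
10 | ethene | C=C | starting material
11 | tert-butyl({2-[(1S,2S,6S)-2-ethenyl-2-methyl-6-[(triethylsilyl)oxy]cyclohexyl]prop-2-en-1-yl}oxy)dimethylsilane | C=C[C@]1(C)CCC[C@H](O[Si](CC)(CC)CC)[C@@H]1C(=C)CO[Si](C)(C)C(C)(C)C | intermediate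
12 | 10β-methyl-10α-vinyl-5α-[3-(TBS-oxy)prop-1-en-2-yl]cyclohexan-6α-ol | C=C[C@]1(C)CCC[C@H](O)[C@@H]1C(=C)CO[Si](C)(C)C(C)(C)C | intermediate
13 | 10β-methyl-10α-vinyl-5α-[3-(TBS-oxy)prop-1-en-2-yl]cyclohexan-6-one | C=C[C@]1(C)CCCC(=O)[C@@H]1C(=C)CO[Si](C)(C)C(C)(C)C | intermediate
14 | 6-(trimethylsilyloxy)-10β-methyl-10α-vinyl-5α-[3-(TBS-oxy)prop-1-en-2-yl]cyclohex-6-ene (C6=C7 enol ether) | C=C[C@]1(C)CCC=C(O[Si](C)(C)C)[C@@H]1C(=C)CO[Si](C)(C)C(C)(C)C | intermediate (not isolated)
15 | 10β-methyl-10α-vinyl-5α-[3-(TBS-oxy)prop-1-en-2-yl]cyclohex-7-en-6-one | C=C[C@]1(C)CC=CC(=O)[C@@H]1C(=C)CO[Si](C)(C)C(C)(C)C | intermediate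
16 | 7-iodo-10β-methyl-10α-vinyl-5α-[3-(TBS-oxy)prop-1-en-2-yl]cyclohex-7-en-6-one | C=C[C@]1(C)CC=C(I)C(=O)[C@@H]1C(=C)CO[Si](C)(C)C(C)(C)C | intermediate
17 | (6S)-7-iodo-10β-methyl-10α-vinyl-5α-[3-(TBS-oxy)prop-1-en-2-yl]cyclohex-7-en-6β-ol | C=C[C@]1(C)CC=C(I)[C@@H](O)[C@@H]1C(=C)CO[Si](C)(C)C(C)(C)C | intermediate
18 | 2,3-dibromoprop-1-ene | C=C(Br)CBr | starting material
19 | (4-methoxyphenyl)methanol | COc1ccc(CO)cc1 | starting material
20 | 1-{[(2-bromoprop-2-en-1-yl)oxy]methyl}-4-methoxybenzene | C=C(Br)COCc1ccc(OC)cc1 | intermediate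
21 | {3-[(4-methoxybenzyl)oxy]prop-1-en-2-yl}lithium | [Li]C(=C)COCc1ccc(OC)cc1 | intermediate (not isolated)
22 | tributyl{3-[(4-methoxybenzyl)oxy]prop-1-en-2-yl}stannane | CCCC[Sn](CCCC)(CCCC)C(=C)COCc1ccc(OC)cc1 | intermediate
23 | 7-[3-(PMB-oxy)prop-1-en-2-yl]-10β-methyl-10α-vinyl-5α-[3-(TBS-oxy)prop-1-en-2-yl]cyclohex-7-en-6β-ol | C=C[C@]1(C)CC=C(C(=C)COCc2ccc(OC)cc2)[C@@H](O)[C@@H]1C(=C)CO[Si](C)(C)C(C)(C)C | intermediate
24 | 7β,8β-epoxy-7α-[3-(PMB-oxy)prop-1-en-2-yl]-10β-methyl-10α-vinyl-5α-[3-(TBS-oxy)prop-1-en-2-yl]cyclohexan-6β-ol | C=C[C@]1(C)C[C@H]2O[C@@]2(C(=C)COCc3ccc(OC)cc3)[C@@H](O)[C@@H]1C(=C)CO[Si](C)(C)C(C)(C)C | intermediate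
25 | 7β,8β-epoxy-7α-[3-(PMB-oxy)prop-1-en-2-yl]-10β-methyl-6β-(TES-oxy)-10α-vinyl-5α-[3-(TBS-oxy)prop-1-en-2-yl]cyclohexane | C=C[C@]1(C)C[C@H]2O[C@@]2(C(=C)COCc3ccc(OC)cc3)[C@@H](O[Si](CC)(CC)CC)[C@@H]1C(=C)CO[Si](C)(C)C(C)(C)C | intermediate
26 | 7β-[3-(PMB-oxy)prop-1-en-2-yl]-10β-methyl-6β-(TES-oxy)-10α-vinyl-5α-[3-(TBS-oxy)prop-1-en-2-yl]cyclohexan-8β-ol | C=C[C@]1(C)C[C@@H](O)[C@@H](C(=C)COCc2ccc(OC)cc2)[C@@H](O[Si](CC)(CC)CC)[C@@H]1C(=C)CO[Si](C)(C)C(C)(C)C | intermediate
27 | methyl (2S)-2,3-dihydroxypropanoate | COC(=O)[C@@H](O)CO | starting material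
28 | methyl (2S)-2,3-bis(TBS-oxy)propanoate | COC(=O)[C@@H](O[Si](C)(C)C(C)(C)C)CO[Si](C)(C)C(C)(C)C | intermediate
29 | (2S)-2,3-bis(TBS-oxy)-N-methoxy-N-methylpropanamide | CON(C)C(=O)[C@@H](O[Si](C)(C)C(C)(C)C)CO[Si](C)(C)C(C)(C)C | intermediate
30 | (3S)-3,4-bis(TBS-oxy)butan-2-one | CC(=O)[C@@H](O[Si](C)(C)C(C)(C)C)CO[Si](C)(C)C(C)(C)C | intermediate
31 | (3S)-3,4-bis(TBS-oxy)but-1-en-2-yl trifluoromethanesulfonate | C=C(OS(=O)(=O)C(F)(F)F)[C@@H](O[Si](C)(C)C(C)(C)C)CO[Si](C)(C)C(C)(C)C | intermediate
32 | acetic (3R)-3,4-bis(TBS-oxy)-2-methylidenebutanoic anhydride | CC(=O)OC(=O)C(=C)[C@@H](O[Si](C)(C)C(C)(C)C)CO[Si](C)(C)C(C)(C)C | intermediate (not isolated)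
33 | (3R)-3,4-bis(TBS-oxy)-2-methylidenebutanoic acid | OC(=O)C(=C)[C@@H](O[Si](C)(C)C(C)(C)C)CO[Si](C)(C)C(C)(C)C | intermediate
34 | (3R)-3,4-bis(TBS-oxy)-2-methylidenebutanoic 2,4,6-trichlorobenzoic anhydride | Clc1cc(Cl)cc(Cl)c1C(=O)OC(=O)C(=C)[C@@H](O[Si](C)(C)C(C)(C)C)CO[Si](C)(C)C(C)(C)C | intermediate (not isolated)
35 | 8β-O-[(3R)-3,4-bis(TBS-oxy)-2-methylidenebutanoyl] ester of 26 | C=C[C@]1(C)C[C@@H](OC(=O)C(=C)[C@@H](O[Si](C)(C)C(C)(C)C)CO[Si](C)(C)C(C)(C)C)[C@@H](C(=C)COCc2ccc(OC)cc2)[C@@H](O[Si](CC)(CC)CC)[C@@H]1C(=C)CO[Si](C)(C)C(C)(C)C | intermediate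
36 | C12 alcohol: 7β-(3-hydroxyprop-1-en-2-yl) analogue of 35 | C=C[C@]1(C)C[C@@H](OC(=O)C(=C)[C@@H](O[Si](C)(C)C(C)(C)C)CO[Si](C)(C)C(C)(C)C)[C@@H](C(=C)CO)[C@@H](O[Si](CC)(CC)CC)[C@@H]1C(=C)CO[Si](C)(C)C(C)(C)C | intermediate
37 | C12 aldehyde: 7β-(3-oxoprop-1-en-2-yl) analogue of 35 | C=C[C@]1(C)C[C@@H](OC(=O)C(=C)[C@@H](O[Si](C)(C)C(C)(C)C)CO[Si](C)(C)C(C)(C)C)[C@@H](C(=C)C=O)[C@@H](O[Si](CC)(CC)CC)[C@@H]1C(=C)CO[Si](C)(C)C(C)(C)C | intermediate (not isolated)
38 | C12 acid: 2-{8β-[(3R)-3,4-bis(TBS-oxy)-2-methylidenebutanoyloxy]-10β-methyl-6β-(TES-oxy)-10α-vinyl-5α-[3-(TBS-oxy)prop-1-en-2-yl]cyclohexan-7β-yl}prop-2-enoic acid | C=C[C@]1(C)C[C@@H](OC(=O)C(=C)[C@@H](O[Si](C)(C)C(C)(C)C)CO[Si](C)(C)C(C)(C)C)[C@@H](C(=C)C(=O)O)[C@@H](O[Si](CC)(CC)CC)[C@@H]1C(=C)CO[Si](C)(C)C(C)(C)C | intermediate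
39 | 2-[(1S,2S,3S,4S,6R)-6-{[(3R)-3,4-dihydroxy-2-methylidenebutanoyl]oxy}-4-ethenyl-2-hydroxy-3-(3-hydroxyprop-1-en-2-yl)-4-methylcyclohexyl]prop-2-enoic acid | C=C[C@]1(C)C[C@@H](OC(=O)C(=C)[C@@H](O)CO)[C@@H](C(=C)C(=O)O)[C@@H](O)[C@@H]1C(=C)CO | target

## Step count and least certain steps

Total: 28 steps. Longest linear sequence: 21 steps (steps 1–13, 16–19 and 25–28, from 1 and 2 to 39).

Step 1 (proposed new method). What may go wrong is loss of regio- or enantiocontrol: head-to-tail addition under Lewis-acid complexation, a background reaction of uncomplexed enone, or Lewis-acid-induced oligomerisation of allene. The fallback uses known chemistry and sets out from 1 and 2. Uncatalysed irradiation (a known head-to-head process) gives 3 together with its antipode, (1S,6R)-6-methyl-8-methylidenebicyclo[4.2.0]octan-2-one F1. NaBH4 reduction gives 4 and the antipodal alcohol (1S,2R,6R)-6-methyl-8-methylidenebicyclo[4.2.0]octan-2-ol F2. Esterification of the mixture with (S)-2-methoxy-2-phenylacetic acid (carbodiimide, DMAP) gives two diastereomers: the (S)-2-methoxy-2-phenylacetate of 4, F3, and the (S)-2-methoxy-2-phenylacetate of the antipodal alcohol, F4. These are separated by chromatography or crystallisation, and methanolysis of F3 (K2CO3, MeOH) returns to the route at 4.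

Step 8 (key step). What may go wrong is slow initiation at the hindered trisubstituted cyclobutene, or ring-opening oligomerisation outrunning capping by ethene. The fallback sets out from 9. Oxidative cleavage of C1=C4 (O3, then PPh3) gives the keto aldehyde 10β-methyl-10α-formyl-5α-[(TBS-oxy)acetyl]-6α-(TES-oxy)cyclohexane F5. Double Wittig methylenation (Ph3P=CH2, excess) installs C2 and C3 and returns to the route at 11.

Step 13. What may go wrong is poor facial selectivity: the branched C5 arm may compete with the iodoalkenyl arm as the large group, and the substrate's own bias may oppose the catalyst. The fallback sets out from 16. Reduction tuned for the opposite face (NaBH4/CeCl3 or the antipodal oxazaborolidine) gives the epimeric alcohol 7-iodo-10β-methyl-10α-vinyl-5α-[3-(TBS-oxy)prop-1-en-2-yl]cyclohex-7-en-6α-ol F6. Mitsunobu inversion with 4-nitrobenzoic acid gives the 6β-(4-nitrobenzoate) F7, and methanolysis returns to the route at 17.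

Step 19. What may go wrong is hydride delivery to the primary terminus C13 (moving the alkene into the ring-exocyclic tetrasubstituted position), β-hydride elimination of the allyl complex, or facial exchange before hydride transfer. The fallback sets out from 25. Zerovalent-palladium-catalysed 1,4-opening with N-isopropylidene-N'-(2-nitrobenzenesulfonyl)hydrazine as nitrogen nucleophile gives the C13 sulfonylhydrazone adduct with a C7=C11 double bond and free 8β-OH, F8. Hydrolysis (trifluoroethanol/water) releases the allylic monoalkyl diazene F9. Its sigmatropic loss of N2 transfers hydrogen to C7 on the less hindered α face and restores C11=C13, returning to the route at 26.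

Step 28. What may go wrong is lactonisation of the liberated C12 acid onto 6-OH, or acyl transfer and expulsion of the side chain during the slow removal of the secondary silyl ether. The fallback sets out from 38. Alkylation of the carboxylate (allyl bromide, K2CO3, DMF) gives the allyl ester of 38, F10. The same fluoride treatment gives the desilylated allyl ester of 39, F11, so that no free acid is exposed to the fluoride medium. Neutral deallylation (Pd(PPh3)4, PhSiH3) returns to the route at 39.

## Further compounds

F1 | step 1 | (1S,6R)-6-methyl-8-methylidenebicyclo[4.2.0]octan-2-one | C3[C@@]1(C)CCCC(=O)[C@H]1C3=C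
F2 | step 1 | (1S,2R,6R)-6-methyl-8-methylidenebicyclo[4.2.0]octan-2-ol | C3[C@@]1(C)CCC[C@@H](O)[C@H]1C3=C
F3 | step 1 | (1R,2S,6S)-6-methyl-8-methylidenebicyclo[4.2.0]octan-2-yl (S)-2-methoxy-2-phenylacetate | C3[C@]1(C)CCC[C@H](OC(=O)[C@@H](OC)c2ccccc2)[C@@H]1C3=C
F4 | step 1 | (1S,2R,6R)-6-methyl-8-methylidenebicyclo[4.2.0]octan-2-yl (S)-2-methoxy-2-phenylacetate | C3[C@@]1(C)CCC[C@@H](OC(=O)[C@@H](OC)c2ccccc2)[C@H]1C3=C
F5 | step 8 | 10β-methyl-10α-formyl-5α-[(TBS-oxy)acetyl]-6α-(TES-oxy)cyclohexane | O=C[C@]1(C)CCC[C@H](O[Si](CC)(CC)CC)[C@@H]1C(=O)CO[Si](C)(C)C(C)(C)C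
F6 | step 13 | 7-iodo-10β-methyl-10α-vinyl-5α-[3-(TBS-oxy)prop-1-en-2-yl]cyclohex-7-en-6α-ol | C=C[C@]1(C)CC=C(I)[C@H](O)[C@@H]1C(=C)CO[Si](C)(C)C(C)(C)C
F7 | step 13 | 7-iodo-10β-methyl-10α-vinyl-5α-[3-(TBS-oxy)prop-1-en-2-yl]cyclohex-7-en-6β-yl 4-nitrobenzoate | C=C[C@]1(C)CC=C(I)[C@@H](OC(=O)c2ccc(cc2)[N+](=O)[O-])[C@@H]1C(=C)CO[Si](C)(C)C(C)(C)C
F8 | step 19 | C13 N-(2-nitrobenzenesulfonyl)-N'-isopropylidene hydrazine adduct with C7=C11 double bond, 8β-OH and 6β-OTES | C=C[C@]1(C)C[C@@H](O)C(=C(CN(N=C(C)C)S(=O)(=O)c2ccccc2[N+](=O)[O-])COCc3ccc(OC)cc3)[C@@H](O[Si](CC)(CC)CC)[C@@H]1C(=C)CO[Si](C)(C)C(C)(C)C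
F9 | step 19 | C13 monoalkyl diazene with C7=C11 double bond, 8β-OH and 6β-OTES | C=C[C@]1(C)C[C@@H](O)C(=C(CN=N)COCc2ccc(OC)cc2)[C@@H](O[Si](CC)(CC)CC)[C@@H]1C(=C)CO[Si](C)(C)C(C)(C)C
F10 | step 28 | prop-2-en-1-yl ester of 38 | C=C[C@]1(C)C[C@@H](OC(=O)C(=C)[C@@H](O[Si](C)(C)C(C)(C)C)CO[Si](C)(C)C(C)(C)C)[C@@H](C(=C)C(=O)OCC=C)[C@@H](O[Si](CC)(CC)CC)[C@@H]1C(=C)CO[Si](C)(C)C(C)(C)C
F11 | step 28 | prop-2-en-1-yl ester of 39 | C=C[C@]1(C)C[C@@H](OC(=O)C(=C)[C@@H](O)CO)[C@@H](C(=C)C(=O)OCC=C)[C@@H](O)[C@@H]1C(=C)CO
A1 | alternative 1 | silicon-tethered triene: 4-(silyloxymethyl)furan-2(5H)-one linked through diisopropylsilylene to the (E)-1,3-bis(silyloxy)diene carrying the methyl acetate arm | C=C(O[Si](C(C)C)(C(C)C)OCC1=CC(=O)OC1)/C(CC(=O)OC)=C/O[Si](C)(C)C(C)(C)C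
A2 | alternative 1 | bridged Diels–Alder adduct: cis-fused C1–O–C4 lactone, C14–O–Si–O–C8 bridge, C7=C8 enol ether, C6 OTBS | C3[C@]1(CO[Si](C(C)C)(C(C)C)O2)CC2=C(CC(=O)OC)[C@@H](O[Si](C)(C)C(C)(C)C)[C@@H]1C(=O)O3
A3 | alternative 2 | open-chain C6 aldehyde with (Z)-2-(bromomethyl)enoate allyl ester, C8 OPMB, C15 OTBS | C=C[C@]([C@H](C=O)C(=C)CO[Si](C)(C)C(C)(C)C)(C)C[C@@H](OCc1ccc(OC)cc1)/C=C(\CBr)C(=O)OCC=C
A4 | alternative 2 | cyclohexane hydroxy ester: 6β-OH, C8 OPMB, C15 OTBS, C12 allyl ester | C=C[C@]1(C)C[C@@H](OCc2ccc(OC)cc2)[C@@H](C(=C)C(=O)OCC=C)[C@@H](O)[C@@H]1C(=C)CO[Si](C)(C)C(C)(C)C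
A5 | alternative 3 | 2-methylene-oxocene: eight-membered enol ether O–C8(=C9)–C7–C6–C5–C10=C1–C2 with C6 OTES, C12 OPMB, C15 OTBS | C=C1[C@@H](C(=C)COCc2ccc(OC)cc2)[C@@H](O[Si](CC)(CC)CC)[C@H](C(=C)CO[Si](C)(C)C(C)(C)C)/C(C)=C\CO1
A6 | alternative 3 | 3-methyl-3-vinylcyclohexanone (C8 ketone) with C5, C6 and C7 substituents in place | C=C[C@]1(C)CC(=O)[C@@H](C(=C)COCc2ccc(OC)cc2)[C@@H](O[Si](CC)(CC)CC)[C@@H]1C(=C)CO[Si](C)(C)C(C)(C)C
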